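Skeleton numbering used for atoms (compound numbers are plain numerals): ring A = C1–C5 and C10, with C18 (methyl on C4), C19 (lactone carbonyl) and C20 (methyl on C10); C6 is the lactone CH–O and C7 the linking CH2; in the bicycle C8 is the quaternary bridgehead, C9–C11–C12 the three-carbon bridge, C13 the CH bridgehead, C14 the one-carbon bridge, C15–C16 the two-carbon bridge and C17 the exocyclic CH2.

## Analysis of the target

The target joins two halves through C7: a cyclohexane (ring A) cis-fused to a γ-lactone (C19–O–C6), and a bicyclo[3.2.1]octane with bridgeheads C8 and C13. Its seven stereocentres fall into two sets, C4/C5/C6/C10 and C8/C13/C15. In the lactone half the ring fusion is cis, C7 lies on the convex face anti to ring A, and the C10 hydroxyl is on the face of ring A that carries H5 and the C4 methyl, so C20 is axial and syn to C19. In the bicycle C13 follows from C8 through the bridge, and the C15 acetate points toward the C9–C12 bridge. The two sets are insulated by C7, so neither can be relied on to control the other. The sensitive groups are the enone, the exocyclic methylene with its allylic acetate, the free tertiary alcohol, and the 1,3-relationship of the C9 carbonyl and the C15 oxygen across quaternary C8, which at the diketone level would be open to retro-Claisen cleavage. The hard points are the all-carbon bridgehead C8, quaternary C4, the C10 carbinol in its less stable configuration, and the oxidation pattern at C9, C15 and C16. The plan rests on one feature: C11=C12 lies in a six-membered ring (C8, C9, C11, C12, C13, C14) spanning the 1,3-positions of a cyclopentane, and of its two allylic carbons only C9 is a methylene, C13 being a bridgehead. The enone can therefore be carried as a plain cyclohexene, closed by metathesis between an allyl group on C8 and a vinyl group on C13, and oxygenated at C9 afterwards.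

## Retrosynthetic reasoning

**32 back to 30.** The enone is unveiled last. Oxidation of the allylic C9 alcohol of 31 gives 32, and 31 comes from 30 by loss of both silyl groups. Holding C9 at the alcohol level until the end means a C9/C15 diketone across C8 never exists, and the Michael acceptor is absent during all basic steps.

**30 back to 25.** The C15 acetate comes from alcohol 29, which is the 1,2-reduction product of methylene ketone 28. The C16=C17 bond is cut back to ketone 25. C16 is the only enolisable position because C8 is quaternary, so the methylenation has no regiochemical choice. The reduction must deliver hydride from the C14 side.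

**25 back to 23.** The C9–O bond is removed to give cyclohexene 23. Oxidants that work through a delocalised allyl intermediate could oxygenate either end of C9–C11–C12. A selenium ene/sigmatropic sequence cannot, because the competing ene pathway would need a C12=C13 bridgehead double bond. The forward step therefore returns oxygen to C9 alone, and the alcohol 24 is silylated to 25 before any base is used.

**23 back to 22.** Cutting C11=C12 opens the six-membered ring and reveals cyclopentanone 22 with an allyl group on C8 and a vinyl group on C13. This is the disconnection that carries the plan: it removes the bridged ring in one step, needs only two unactivated terminal alkenes, and leaves C8 on a monocyclic ketone where it can be set through a planar enolate. The forward reaction has to favour closure over oligomerisation, which requires the two arms cis.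

**22 back to 19.** The C13–vinyl bond is cut to cyclopentenone 21, made from ketone 19 by dehydrogenation toward C16/C13 (the only side with hydrogens). C13 is 1,3 to C8 and the two arms on C8 differ only remotely, so substrate control would be weak. The conjugate addition is therefore placed under ligand control.

**19 back to 18.** The C8–C9 bond is cut. Decarboxylative allylation of allyl β-keto ester 18 generates a planar enolate, and a chiral palladium catalyst chooses its face, which overrides the distant lactone stereocentres. Both C8 epimers of 18 converge.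

**18 back to 14 and 17.** The C7–C8 bond is cut between the stabilised enolate of 17 and primary triflate 14. This is the convergent union of the two halves. 17 is the allyl ester obtained from 15 and 16.

**14 back to 10.** Triflate 14 comes from alcohol 13, freed from benzyl ether 12, which is the silyl ether of carbinol 11. The C10–O bond is traced to the exocyclic alkene of 10 by Markovnikov hydration, which must add oxygen on the convex face.

**10 back to 4 and 1.** Three bonds of ring A are cut: C4–C18 (methylation of 9), C3–C4 (intramolecular alkylation of 8) and C5–C10 (conjugate addition to butenolide 5 of the alkenyl unit from bromide 3). C6 is bought with 4, and every other lactone stereocentre is derived from it by anti addition on a five-membered ring. Bromide 3 comes from alkyne 1. A Diels–Alder construction of ring A from an achiral anhydride and a simple diene was set aside because it gives the racemate and leaves unsaturation at C1=C2, remote from C10.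

## Alternatives that were turned down

**Alternative 1:** Ring A is disconnected at C4–C5 by a [3,3] shift. In the forward sense a six-membered lactone, whose ring oxygen sits on allylic C1 and whose side-chain alkene is C10=C5, is converted to its silyl ketene acetal. Rearrangement then forms C4–C5, breaks C1–O and contracts the ring to cyclohexene acid A1 (C1=C10 alkene, C6 as a silyloxymethyl group).
- For: one stereospecific event creates quaternary C4 and C5 together, with chirality relayed from the C1 carbinol. The alkene is placed correctly for later hydration at C10. On the C4/C5 problem this is as good as or better than the annulation and methylation used here.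
- Against: A1 stops at a C6 primary alcohol. The C6 stereocentre and C7 would have to be added afterwards by addition to an aldehyde next to a quaternary centre, with uncertain facial control, and then lactonised. The enantioenriched rearrangement substrate needs its own synthesis with defined alkene geometry. The bicyclic half is not addressed at all.
- Comparison: the chosen route takes C6 from the chiral pool and keeps the strategic risk in one ring closure.

**Alternative 2:** The lactone is disconnected at C5–C6. An α-chloroalkyl ester of a ring A acid is ionised by a silver salt to an acyloxycarbenium ion at C6. The C5=C10 alkene attacks it on the ester-bearing face, and the C10 cation loses a proton to give A2.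
- For: this is the shortest conceivable entry to the cis-fused lactone. The tether enforces the cis fusion, and A2 lacks only hydration. On step count it clearly beats the eight steps needed here to reach 13.
- Against: the configuration at C6 depends on the face of a nearly unbiased acyclic cation. The C10 cation can lose a proton in more than one direction or be intercepted by the benzyl ether oxygen. Ester-tethered cations cyclise reluctantly because the ester prefers the extended conformation. Quaternary C4 must still be made in enantioenriched form first.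
- Comparison: the chosen route is longer but sets each lactone stereocentre by a predictable event.

**Alternative 3:** The bicycle is disconnected at C12–C13. One-electron oxidation of a cyclopropanol on C8 opens it to a β-keto radical at C12. This adds to C13 of a cyclopentene, and the C16 radical expels a sulfonyl radical from C17, giving A3.
- For: the C9 ketone and the C16 methylene arrive at the right oxidation level in the ring-forming step, with the C15 acetate already present. No allylic oxidation and no methylenation are needed. In redox economy this is superior to the chosen route.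
- Against: A3 lacks the C11=C12 bond, which would have to be introduced by dehydrogenation next to the sensitive methylene acetate. The cyclisation substrate must already contain quaternary C8, set without the help of a planar enolate, together with C15 and an allylic sulfone. Six-membered closure onto a substituted alkene carbon competes with the seven-membered mode and with reduction of the primary radical.
- Comparison: the chosen route offers catalyst-controlled C8, a simple precursor and a well-precedented closure.

Key step: step 15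

Convention in names: LacCH2 = [(3R,3aS,4R,7aR)-4,7a-dimethyl-1-oxo-4-[(triethylsilyl)oxy]octahydro-2-benzofuran-3-yl]methyl (lactone locants: C1 = C19, C3 = C6, C3a = C5, C4 = C10, C7a = C4 of the skeleton).

Assumption: 1, 4, 15, 16 and both antipodes of the two ligands are purchased; the senses of induction in steps 12 and 14 are assigned by analogy with simple 2,2-disubstituted and 3-substituted cyclopentanones and would be inverted by using the other ligand antipode.

## Route

**Step 1**
Reactants: 1 5-chloropent-1-yne
Product: 3 2-bromo-5-chloropent-1-ene, via alkenylborane 2 (not isolated)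
Conditions: B-bromo-9-BBN, CH2Cl2, 0 °C; then AcOH, 0 → 23 °C
Reagents that add atoms: B-bromo-9-borabicyclo[3.3.1]nonane, BrB1C2CCCC1CCC2
Why: Syn bromoboration of the terminal alkyne puts bromine on the internal carbon and boron on the terminus (haloboration), and protonolysis of the C–B bond leaves the 2-bromo-1-alkene; the alkyl chloride is inert.

**Step 2**
Reactants: 4 (S)-5-(hydroxymethyl)furan-2(5H)-one
Product: 5 (S)-5-[(benzyloxy)methyl]furan-2(5H)-one
Conditions: BnOC(=NH)CCl3, TfOH (5 mol %), CH2Cl2/cyclohexane, 0 → 23 °C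
Reagents that add atoms: benzyl 2,2,2-trichloroacetimidate, ClC(Cl)(Cl)C(=N)OCc1ccccc1
Why: Acid-catalysed benzylation with the imidate avoids base, which would enolise the butenolide and erode C6.

**Step 3**
Reactants: 3 2-bromo-5-chloropent-1-ene; 5 (S)-5-[(benzyloxy)methyl]furan-2(5H)-one
Product: 8 (4R,5S)-5-[(benzyloxy)methyl]-4-(5-chloropent-1-en-2-yl)oxolan-2-one, via alkenyllithium 6 (not isolated), via cuprate 7 (not isolated)
Conditions: 3, t-BuLi (2 equiv), Et2O, −78 °C; CuI (0.5 equiv), THF, −78 → −40 °C; 5, −78 °C; aq. NH4Cl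
Reagents that add atoms: none
Why: Bromine–lithium exchange at −78 °C spares the alkyl chloride, and the Gilman cuprate adds 1,4 to the butenolide anti to the benzyloxymethyl group (cuprate conjugate addition to γ-substituted butenolides), which sets C5 trans to C7.

**Step 4**
Reactants: 8 (4R,5S)-5-[(benzyloxy)methyl]-4-(5-chloropent-1-en-2-yl)oxolan-2-one
Product: 9 (3S,3aR,7aR)-3-[(benzyloxy)methyl]-4-methylidenehexahydro-2-benzofuran-1(3H)-one
Conditions: KN(SiMe3)2, THF, −78 → 23 °C
Reagents that add atoms: none
Why: The potassium lactone enolate displaces the tethered primary chloride (6-exo-tet intramolecular enolate alkylation, the closing half of a methylenecyclohexane annulation); the short tether reaches only the face on which it is anchored, so the fusion is cis.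

**Step 5**
Reactants: 9 (3S,3aR,7aR)-3-[(benzyloxy)methyl]-4-methylidenehexahydro-2-benzofuran-1(3H)-one
Product: 10 (3S,3aS,7aR)-3-[(benzyloxy)methyl]-7a-methyl-4-methylidenehexahydro-2-benzofuran-1(3H)-one
Conditions: LiN(i-Pr)2, THF, −78 °C; MeI, −78 → −20 °C
Reagents that add atoms: iodomethane, CI
Why: Enolate alkylation at the ring-fusion carbon takes place on the convex face, anti to ring A, which keeps the fusion cis and places the C4 methyl syn to H5.

**Step 6**
Reactants: 10 (3S,3aS,7aR)-3-[(benzyloxy)methyl]-7a-methyl-4-methylidenehexahydro-2-benzofuran-1(3H)-one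
Product: 11 (3S,3aS,4R,7aR)-3-[(benzyloxy)methyl]-4-hydroxy-4,7a-dimethylhexahydro-2-benzofuran-1(3H)-one
Conditions: Co(acac)2 (20 mol %), PhSiH3, O2 (1 atm), THF, 23 °C
Reagents that add atoms: dioxygen, O=O
Why: Mukaiyama hydration: hydrogen-atom transfer to the terminal carbon gives the tertiary C10 radical (Markovnikov), which should capture O2 on the convex face, away from the pseudo-axial C19, so the hydroxyl is syn to H5 and the new methyl C20 syn to C6.

**Step 7**
Reactants: 11 (3S,3aS,4R,7aR)-3-[(benzyloxy)methyl]-4-hydroxy-4,7a-dimethylhexahydro-2-benzofuran-1(3H)-one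
Product: 12 (3S,3aS,4R,7aR)-3-[(benzyloxy)methyl]-4,7a-dimethyl-4-[(triethylsilyl)oxy]hexahydro-2-benzofuran-1(3H)-one
Conditions: Et3SiOTf, 2,6-lutidine, CH2Cl2, 0 °C
Reagents that add atoms: triethylsilyl trifluoromethanesulfonate, CC[Si](CC)(CC)OS(=O)(=O)C(F)(F)F
Why: The hindered tertiary alcohol needs the silyl triflate; the lactone has no α-hydrogen and is untouched.

**Step 8**
Reactants: 12 (3S,3aS,4R,7aR)-3-[(benzyloxy)methyl]-4,7a-dimethyl-4-[(triethylsilyl)oxy]hexahydro-2-benzofuran-1(3H)-one
Product: 13 (3S,3aS,4R,7aR)-3-(hydroxymethyl)-4,7a-dimethyl-4-[(triethylsilyl)oxy]hexahydro-2-benzofuran-1(3H)-one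
Conditions: H2 (1 atm), Pd/C (10 %), EtOAc, 23 °C
Reagents that add atoms: none
Why: Hydrogenolysis of the benzyl ether; no alkene remains, and the silyl ether and lactone are stable in a neutral solvent.

**Step 9**
Reactants: 13 (3S,3aS,4R,7aR)-3-(hydroxymethyl)-4,7a-dimethyl-4-[(triethylsilyl)oxy]hexahydro-2-benzofuran-1(3H)-one
Product: 14 [(3S,3aS,4R,7aR)-4,7a-dimethyl-1-oxo-4-[(triethylsilyl)oxy]octahydro-2-benzofuran-3-yl]methyl trifluoromethanesulfonate
Conditions: Tf2O, pyridine, CH2Cl2, −78 → −20 °C; used at once
Reagents that add atoms: trifluoromethanesulfonic anhydride, O=S(=O)(OS(=O)(=O)C(F)(F)F)C(F)(F)F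
Why: Sulfonylation of the only free hydroxyl gives a primary triflate reactive enough for SN2 at a β-branched, β-oxygenated carbon.

**Step 10**
Reactants: 15 methyl 2-oxocyclopentane-1-carboxylate; 16 prop-2-en-1-ol
Product: 17 prop-2-en-1-yl 2-oxocyclopentane-1-carboxylate
Conditions: DMAP (20 mol %), toluene, reflux, 4 Å sieves (removal of MeOH)
Reagents that add atoms: none
Why: Amine-catalysed transesterification of a β-keto ester, driven by removal of methanol.

**Step 11**
Reactants: 14 [(3S,3aS,4R,7aR)-4,7a-dimethyl-1-oxo-4-[(triethylsilyl)oxy]octahydro-2-benzofuran-3-yl]methyl trifluoromethanesulfonate; 17 prop-2-en-1-yl 2-oxocyclopentane-1-carboxylate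
Product: 18 prop-2-en-1-yl 1-(LacCH2)-2-oxocyclopentane-1-carboxylate (both C8 epimers)
Conditions: 17, NaH, THF, 0 °C; then 14, 0 → 23 °C
Reagents that add atoms: none
Why: C-alkylation of the sodium β-keto ester enolate by the primary triflate (SN2; a tight ion pair in THF favours carbon over oxygen); the C8 epimers are not separated because the next step passes through a planar enolate.

**Step 12**
Reactants: 18 prop-2-en-1-yl 1-(LacCH2)-2-oxocyclopentane-1-carboxylate (both C8 epimers)
Product: 19 (2R)-2-(LacCH2)-2-(prop-2-en-1-yl)cyclopentan-1-one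
Conditions: Pd2(dba)3 (5 mol %), (R)-t-BuPHOX (12.5 mol %), toluene, 30 °C
Reagents that add atoms: none
Why: Decarboxylative asymmetric allylic alkylation: zerovalent palladium ionises the allyl ester, CO2 is lost, and the enolate is allylated on the face chosen by the phosphinooxazoline, so both epimers of 18 converge and C8 is set by the catalyst, not by the remote lactone.

**Step 13**
Reactants: 19 (2R)-2-(LacCH2)-2-(prop-2-en-1-yl)cyclopentan-1-one
Product: 21 (5S)-5-(LacCH2)-5-(prop-2-en-1-yl)cyclopent-2-en-1-one, via silyl enol ether 20 (not isolated)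
Conditions: LiN(SiMe3)2, Me3SiCl, THF, −78 °C; then Pd(OAc)2 (1.1 equiv), MeCN, 23 °C
Reagents that add atoms: none
Why: Saegusa–Ito oxidation: the ketone enolises only toward C16, the silyl enol ether transmetallates to divalent palladium, and β-hydride elimination from C13 gives the enone; the lactone has no α-hydrogen.

**Step 14**
Reactants: 21 (5S)-5-(LacCH2)-5-(prop-2-en-1-yl)cyclopent-2-en-1-one
Product: 22 (2S,4R)-4-ethenyl-2-(LacCH2)-2-(prop-2-en-1-yl)cyclopentan-1-one
Conditions: [Rh(cod)2]BF4 (5 mol %), (R)-BINAP (6 mol %), CH2=CHBF3K, Et3N, toluene/H2O (10:1), 40 °C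
Reagents that add atoms: potassium vinyltrifluoroborate, C=C[B-](F)(F)F.[K+]
Why: Rhodium–bisphosphine-catalysed asymmetric 1,4-addition of an alkenylboron reagent to a cyclic enone: the vinyl–rhodium species inserts the unhindered C13=C16 bond, and the ligand, not the remote C8 centre, fixes C13 so that vinyl is cis to allyl.

**Step 15**
Reactants: 22 (2S,4R)-4-ethenyl-2-(LacCH2)-2-(prop-2-en-1-yl)cyclopentan-1-one
Product: 23 (1R,5S)-5-(LacCH2)bicyclo[3.2.1]oct-2-en-6-one
Conditions: second-generation Grubbs catalyst (H2IMes)(PCy3)Cl2Ru=CHPh (5 mol %), CH2Cl2 (0.005 M), 40 °C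
Reagents that add atoms: none
Why: The ruthenium benzylidene exchanges onto one of the two monosubstituted alkenes (probably the vinyl group on C13, the allyl arm being neopentylic), the new alkylidene adds across the other alkene to a ruthenacyclobutane, and cycloreversion releases the C11=C12 bond and a ruthenium methylidene while ethene leaves the solution. The closest known reaction type is ring-closing metathesis of cis-1,3-dialkenyl cycloalkanes to bridged bicycloalkenes. One ring is closed, the six-membered ring C8–C9–C11=C12–C13–C14, by joining the ends of two chains anchored 1,3 on the cyclopentanone, which turns the monocycle into the bicyclo[3.2.1]oct-2-ene; the ring size allows only the Z alkene. No stereocentre is created, and C8 and C13 are carried unchanged as the bridgeheads. The selectivity needed is cyclisation over acyclic diene oligomerisation, and it is secured by the cis relationship of the two arms, which lets both reach the same face of an envelope cyclopentanone, and by high dilution; the trans isomer cannot close, so any C13 epimer is left behind. The ketone, the lactone and the silyl ether do not react with the ruthenium carbene, and no other alkene is present. Because C9 is still a methylene, the allyl arm is an ordinary terminal olefin and not an electron-poor enone.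

**Step 16**
Reactants: 23 (1R,5S)-5-(LacCH2)bicyclo[3.2.1]oct-2-en-6-one
Product: 24 (1R,4R,5S)-4-hydroxy-5-(LacCH2)bicyclo[3.2.1]oct-2-en-6-one
Conditions: SeO2 (0.5 equiv), t-BuOOH, CH2Cl2, 23 → 40 °C
Reagents that add atoms: selenium dioxide, O=[Se]=O (transfers the oxygen atom); tert-butyl hydroperoxide, CC(C)(C)OO (reoxidises selenium, ultimate oxygen source)
Why: Allylic hydroxylation by ene reaction and [2,3]-sigmatropic shift: selenium can bond only to C12 with hydrogen transfer from C9, since the other ene mode would need a C12=C13 bridgehead double bond, so oxygen returns to C9 and C11=C12 is restored. Attack on the alkene face turned away from the C15–C16 bridge should give mainly the epimer drawn; the C9 configuration is of no consequence.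

**Step 17**
Reactants: 24 (1R,4R,5S)-4-hydroxy-5-(LacCH2)bicyclo[3.2.1]oct-2-en-6-one
Product: 25 (1R,4R,5S)-5-(LacCH2)-4-[(triethylsilyl)oxy]bicyclo[3.2.1]oct-2-en-6-one
Conditions: Et3SiCl, imidazole, DMAP (cat.), CH2Cl2, 0 → 23 °C
Reagents that add atoms: chlorotriethylsilane, CC[Si](Cl)(CC)CC
Why: Silylation with the chloride and imidazole does not enolise the C15 ketone, and it masks the β-hydroxy ketone against retro-aldol cleavage in the next step.

**Step 18**
Reactants: 25 (1R,4R,5S)-5-(LacCH2)-4-[(triethylsilyl)oxy]bicyclo[3.2.1]oct-2-en-6-one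
Product: 28 (1S,4R,5S)-5-(LacCH2)-7-methylidene-4-[(triethylsilyl)oxy]bicyclo[3.2.1]oct-2-en-6-one, via Mannich base 26 (not isolated), via ammonium iodide 27 (not isolated)
Conditions: LiN(SiMe3)2, THF, −78 °C; CH2=NMe2 I, −78 → 23 °C; MeI, CH2Cl2; DBU, 23 °C
Reagents that add atoms: N,N-dimethylmethyleneiminium iodide (Eschenmoser's salt), C=[N+](C)C.[I-]
Why: Eschenmoser methylenation: the lithium enolate (C16 is the only enolisable carbon) undergoes a Mannich reaction, and quaternisation followed by E1cB loss of trimethylamine gives the α-methylene ketone.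

**Step 19**
Reactants: 28 (1S,4R,5S)-5-(LacCH2)-7-methylidene-4-[(triethylsilyl)oxy]bicyclo[3.2.1]oct-2-en-6-one
Product: 29 (1S,4R,5R,6R)-5-(LacCH2)-7-methylidene-4-[(triethylsilyl)oxy]bicyclo[3.2.1]oct-2-en-6-ol
Conditions: NaBH4, CeCl3·7H2O, MeOH, −78 → −40 °C
Reagents that add atoms: none
Why: Luche 1,2-reduction: hydride reaches the C15 carbonyl from the side of the one-carbon bridge C14, the other face being screened by the C9–C11–C12 bridge, so the hydroxyl ends up syn to that bridge as in the target; cerium suppresses conjugate reduction.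

**Step 20**
Reactants: 29 (1S,4R,5R,6R)-5-(LacCH2)-7-methylidene-4-[(triethylsilyl)oxy]bicyclo[3.2.1]oct-2-en-6-ol
Product: 30 (1S,4R,5R,6R)-5-(LacCH2)-7-methylidene-4-[(triethylsilyl)oxy]bicyclo[3.2.1]oct-2-en-6-yl acetate
Conditions: Ac2O, pyridine, DMAP (cat.), CH2Cl2, 23 °C
Reagents that add atoms: acetic anhydride, CC(=O)OC(C)=O
Why: Nucleophile-catalysed acylation of the only free hydroxyl.

**Step 21**
Reactants: 30 (1S,4R,5R,6R)-5-(LacCH2)-7-methylidene-4-[(triethylsilyl)oxy]bicyclo[3.2.1]oct-2-en-6-yl acetate
Product: 31 (1S,4R,5S,6R)-4-hydroxy-5-{[(3R,3aS,4R,7aR)-4-hydroxy-4,7a-dimethyl-1-oxooctahydro-2-benzofuran-3-yl]methyl}-7-methylidenebicyclo[3.2.1]oct-2-en-6-yl acetate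
Conditions: HF·pyridine, pyridine, THF, 0 → 23 °C
Reagents that add atoms: none
Why: Buffered fluoride cleaves both triethylsilyl ethers while sparing the allylic acetate and lactone; the mildly acidic medium disfavours acetyl migration from O15 to O9.

**Step 22**
Reactants: 31 (1S,4R,5S,6R)-4-hydroxy-5-{[(3R,3aS,4R,7aR)-4-hydroxy-4,7a-dimethyl-1-oxooctahydro-2-benzofuran-3-yl]methyl}-7-methylidenebicyclo[3.2.1]oct-2-en-6-yl acetate
Product: 32 (1S,5R,6R)-5-{[(3R,3aS,4R,7aR)-4-hydroxy-4,7a-dimethyl-1-oxooctahydro-2-benzofuran-3-yl]methyl}-7-methylidene-4-oxobicyclo[3.2.1]oct-2-en-6-yl acetate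
Conditions: Dess–Martin periodinane, pyridine, CH2Cl2, 0 → 23 °C
Reagents that add atoms: none
Why: Dess–Martin oxidation of the secondary allylic alcohol gives the enone; the tertiary C10 alcohol cannot be oxidised, and the conditions are too mild to disturb the β-acetoxy ketone.

## Compound list

1 | 5-chloropent-1-yne | ClCCCC#C | starting material
2 | B-[(Z)-2-bromo-5-chloropent-1-en-1-yl]-9-borabicyclo[3.3.1]nonane | ClCCC/C(Br)=C/B1C2CCCC1CCC2 | intermediate
3 | 2-bromo-5-chloropent-1-ene | C=C(Br)CCCCl | intermediate
4 | (S)-5-(hydroxymethyl)furan-2(5H)-one | OC[C@H]1OC(=O)C=C1 | starting material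
5 | (S)-5-[(benzyloxy)methyl]furan-2(5H)-one | c1ccccc1COC[C@H]1OC(=O)C=C1 | intermediate
6 | (5-chloropent-1-en-2-yl)lithium | [Li]C(=C)CCCCl | intermediate
7 | lithium bis(5-chloropent-1-en-2-yl)cuprate | [Li+].C=C(CCCCl)[Cu-]C(=C)CCCCl | intermediate
8 | (4R,5S)-5-[(benzyloxy)methyl]-4-(5-chloropent-1-en-2-yl)oxolan-2-one | c1ccccc1COC[C@H]1OC(=O)C[C@@H]1C(=C)CCCCl | intermediate
9 | (3S,3aR,7aR)-3-[(benzyloxy)methyl]-4-methylidenehexahydro-2-benzofuran-1(3H)-one (cis-fused) | c1ccccc1COC[C@H]3OC(=O)[C@@H]4CCCC(=C)[C@H]34 | intermediate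
10 | (3S,3aS,7aR)-3-[(benzyloxy)methyl]-7a-methyl-4-methylidenehexahydro-2-benzofuran-1(3H)-one | c1ccccc1COC[C@H]3OC(=O)[C@]4(C)CCCC(=C)[C@H]34 | intermediate
11 | (3S,3aS,4R,7aR)-3-[(benzyloxy)methyl]-4-hydroxy-4,7a-dimethylhexahydro-2-benzofuran-1(3H)-one | c1ccccc1COC[C@H]3OC(=O)[C@]4(C)CCC[C@@](C)(O)[C@H]34 | intermediate
12 | (3S,3aS,4R,7aR)-3-[(benzyloxy)methyl]-4,7a-dimethyl-4-[(triethylsilyl)oxy]hexahydro-2-benzofuran-1(3H)-one | c1ccccc1COC[C@H]3OC(=O)[C@]4(C)CCC[C@@](C)(O[Si](CC)(CC)CC)[C@H]34 | intermediate
13 | (3S,3aS,4R,7aR)-3-(hydroxymethyl)-4,7a-dimethyl-4-[(triethylsilyl)oxy]hexahydro-2-benzofuran-1(3H)-one | OC[C@H]3OC(=O)[C@]4(C)CCC[C@@](C)(O[Si](CC)(CC)CC)[C@H]34 | intermediate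
14 | [(3S,3aS,4R,7aR)-4,7a-dimethyl-1-oxo-4-[(triethylsilyl)oxy]octahydro-2-benzofuran-3-yl]methyl trifluoromethanesulfonate | FC(F)(F)S(=O)(=O)OC[C@H]3OC(=O)[C@]4(C)CCC[C@@](C)(O[Si](CC)(CC)CC)[C@H]34 | intermediate
15 | methyl 2-oxocyclopentane-1-carboxylate | COC(=O)C1CCCC1=O | starting material
16 | prop-2-en-1-ol | C=CCO | starting material
17 | prop-2-en-1-yl 2-oxocyclopentane-1-carboxylate | C=CCOC(=O)C1CCCC1=O | intermediate
18 | prop-2-en-1-yl 1-(LacCH2)-2-oxocyclopentane-1-carboxylate (both C8 epimers) | C=CCOC(=O)C1(C[C@H]3OC(=O)[C@]4(C)CCC[C@@](C)(O[Si](CC)(CC)CC)[C@H]34)CCCC1=O | intermediate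
19 | (2R)-2-(LacCH2)-2-(prop-2-en-1-yl)cyclopentan-1-one | C=CC[C@@]1(C[C@H]3OC(=O)[C@]4(C)CCC[C@@](C)(O[Si](CC)(CC)CC)[C@H]34)CCCC1=O | intermediate
20 | trimethyl{[5-(LacCH2)-5-(prop-2-en-1-yl)cyclopent-1-en-1-yl]oxy}silane (C8 as in 19) | C=CC[C@@]1(C[C@H]3OC(=O)[C@]4(C)CCC[C@@](C)(O[Si](CC)(CC)CC)[C@H]34)CCC=C1O[Si](C)(C)C | intermediate
21 | (5S)-5-(LacCH2)-5-(prop-2-en-1-yl)cyclopent-2-en-1-one | C=CC[C@@]1(C[C@H]3OC(=O)[C@]4(C)CCC[C@@](C)(O[Si](CC)(CC)CC)[C@H]34)CC=CC1=O | intermediate
22 | (2S,4R)-4-ethenyl-2-(LacCH2)-2-(prop-2-en-1-yl)cyclopentan-1-one (allyl and vinyl cis) | C=CC[C@@]1(C[C@H]3OC(=O)[C@]4(C)CCC[C@@](C)(O[Si](CC)(CC)CC)[C@H]34)C[C@@H](C=C)CC1=O | intermediate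
23 | (1R,5S)-5-(LacCH2)bicyclo[3.2.1]oct-2-en-6-one | C1[C@@H]2C=CC[C@@](C[C@H]3OC(=O)[C@]4(C)CCC[C@@](C)(O[Si](CC)(CC)CC)[C@H]34)(C2)C1=O | intermediate
24 | (1R,4R,5S)-4-hydroxy-5-(LacCH2)bicyclo[3.2.1]oct-2-en-6-one (C9 hydroxyl anti to the C15–C16 bridge, expected major epimer) | C1[C@@H]2C=C[C@@H](O)[C@@](C[C@H]3OC(=O)[C@]4(C)CCC[C@@](C)(O[Si](CC)(CC)CC)[C@H]34)(C2)C1=O | intermediate
25 | (1R,4R,5S)-5-(LacCH2)-4-[(triethylsilyl)oxy]bicyclo[3.2.1]oct-2-en-6-one | C1[C@@H]2C=C[C@@H](O[Si](CC)(CC)CC)[C@@](C[C@H]3OC(=O)[C@]4(C)CCC[C@@](C)(O[Si](CC)(CC)CC)[C@H]34)(C2)C1=O | intermediate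
26 | 7-[(dimethylamino)methyl] derivative of 25 (C16 epimers) | CN(C)CC1[C@@H]2C=C[C@@H](O[Si](CC)(CC)CC)[C@@](C[C@H]3OC(=O)[C@]4(C)CCC[C@@](C)(O[Si](CC)(CC)CC)[C@H]34)(C2)C1=O | intermediate
27 | trimethylammonium iodide obtained from 26 by N-methylation | C[N+](C)(C)CC1[C@@H]2C=C[C@@H](O[Si](CC)(CC)CC)[C@@](C[C@H]3OC(=O)[C@]4(C)CCC[C@@](C)(O[Si](CC)(CC)CC)[C@H]34)(C2)C1=O.[I-] | intermediate
28 | (1S,4R,5S)-5-(LacCH2)-7-methylidene-4-[(triethylsilyl)oxy]bicyclo[3.2.1]oct-2-en-6-one | C=C1[C@@H]2C=C[C@@H](O[Si](CC)(CC)CC)[C@@](C[C@H]3OC(=O)[C@]4(C)CCC[C@@](C)(O[Si](CC)(CC)CC)[C@H]34)(C2)C1=O | intermediate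
29 | (1S,4R,5R,6R)-5-(LacCH2)-7-methylidene-4-[(triethylsilyl)oxy]bicyclo[3.2.1]oct-2-en-6-ol (hydroxyl syn to the C9–C12 bridge) | C=C1[C@@H]2C=C[C@@H](O[Si](CC)(CC)CC)[C@@](C[C@H]3OC(=O)[C@]4(C)CCC[C@@](C)(O[Si](CC)(CC)CC)[C@H]34)(C2)[C@@H]1O | intermediate
30 | (1S,4R,5R,6R)-5-(LacCH2)-7-methylidene-4-[(triethylsilyl)oxy]bicyclo[3.2.1]oct-2-en-6-yl acetate | C=C1[C@@H]2C=C[C@@H](O[Si](CC)(CC)CC)[C@@](C[C@H]3OC(=O)[C@]4(C)CCC[C@@](C)(O[Si](CC)(CC)CC)[C@H]34)(C2)[C@@H]1OC(C)=O | intermediate
31 | (1S,4R,5S,6R)-4-hydroxy-5-{[(3R,3aS,4R,7aR)-4-hydroxy-4,7a-dimethyl-1-oxooctahydro-2-benzofuran-3-yl]methyl}-7-methylidenebicyclo[3.2.1]oct-2-en-6-yl acetate | C=C1[C@@H]2C=C[C@@H](O)[C@@](C[C@H]3OC(=O)[C@]4(C)CCC[C@@](C)(O)[C@H]34)(C2)[C@@H]1OC(C)=O | intermediate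
32 | (1S,5R,6R)-5-{[(3R,3aS,4R,7aR)-4-hydroxy-4,7a-dimethyl-1-oxooctahydro-2-benzofuran-3-yl]methyl}-7-methylidene-4-oxobicyclo[3.2.1]oct-2-en-6-yl acetate (CNP0172716.1) | C=C1[C@@H]2C=CC(=O)[C@@](C[C@H]3OC(=O)[C@]4(C)CCC[C@@](C)(O)[C@H]34)(C2)[C@@H]1OC(C)=O | target

## Step count and least certain steps

Total step count: 22. Longest linear sequence: 20 steps (steps 2–9 and 11–22, counted from 4); steps 1 and 10 supply side components.

**Step 15 (key step).** The closure may be outrun by intermolecular metathesis, or may stall because the alkylidene formed on the allyl arm is held by the C15 carbonyl oxygen and because the ring being formed is bridged. Migration of the allyl double bond by ruthenium hydrides would also remove the substrate. Fallback, setting out from 22: the ketone is reduced (NaBH4, MeOH) to the cyclopentanol F1 as a mixture of C15 epimers. This substrate has no chelating carbonyl and an sp3 carbon in the future two-carbon bridge. It is closed with the same catalyst to the bicyclic alcohol F2, and Dess–Martin oxidation returns to 23.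

**Step 6.** Capture of O2 by the planar C10 radical may show poor facial selectivity, since a free radical discriminates less than a concerted addition and the wanted isomer is the less stable one. Fallback, setting out from 10: the exocyclic alkene is epoxidised with a peracid on the convex face to the spiro-epoxide F3. Iodide (LiI, AcOH, THF) opens it at the primary carbon to the iodohydrin F4, and Bu3SnH/AIBN removes iodine, which returns to 11.

**Step 11.** Alkylation at oxygen of the ambident enolate by the hard triflate may compete. Slow substitution at the β-branched carbon may also allow loss of the triflate through participation of the C10 silyl ether oxygen. Fallback, setting out from 14: the triflate alkylates the lithium azaenolate of cyclopentanone N,N-dimethylhydrazone (LiN(i-Pr)2, THF, −78 → 0 °C), a far stronger carbon nucleophile, to give the hydrazone F5. Mild hydrolysis (aqueous oxalic acid) gives the ketone F6. Me3SiCl, NaI and Et3N in MeCN give the more substituted silyl enol ether F7. Palladium-catalysed asymmetric allylation of F7 (Pd2(dba)3, (R)-t-BuPHOX, diallyl carbonate, Bu4N[Ph3SiF2], THF) returns to 19.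

**Step 14.** Ligand control may be eroded in a mismatched pairing with C8, or the vinylboron reagent may be lost by protodeboronation before transmetallation. Fallback, setting out from 21: copper-catalysed addition of vinylmagnesium bromide (CuI, Me3SiCl, THF, −78 °C) under substrate control gives 22 together with its C13 epimer F8. The mixture is taken into step 15, where only 22 can cyclise, and F8 is removed from 23 by chromatography.

**Step 16.** The ene reaction of the cis-disubstituted alkene may be sluggish, which gives time for α-oxidation at C16 or over-oxidation of C9 to the ketone level. Fallback, setting out from 23 and using a hydrogen-abstraction oxidant late: 23 is methylenated as in step 18 to the methylene ketone F9, reduced as in step 19 to the alcohol F10 and acetylated to the acetate F11. C9 is then oxidised directly with CrO3·3,5-dimethylpyrazole (CH2Cl2, −20 °C) to the silylated enone F12, which must be separated from the isomer oxygenated at C12. HF·pyridine then gives 32.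

## Further compounds

F1 | step 15 | (2S,4R)-4-ethenyl-2-(LacCH2)-2-(prop-2-en-1-yl)cyclopentan-1-ol (C15 epimers) | C=CC[C@@]1(C[C@H]3OC(=O)[C@]4(C)CCC[C@@](C)(O[Si](CC)(CC)CC)[C@H]34)C[C@@H](C=C)CC1O
F2 | step 15 | (1R,5S)-5-(LacCH2)bicyclo[3.2.1]oct-2-en-6-ol (C15 epimers) | C1[C@@H]2C=CC[C@@](C[C@H]3OC(=O)[C@]4(C)CCC[C@@](C)(O[Si](CC)(CC)CC)[C@H]34)(C2)C1O
F3 | step 6 | (3S,3aS,7aR)-3-[(benzyloxy)methyl]-7a-methylhexahydro-1H-spiro[2-benzofuran-4,2'-oxiran]-1-one (oxirane oxygen syn to H-3a) | c1ccccc1COC[C@H]3OC(=O)[C@]4(C)CCC[C@@](C5)(O5)[C@H]34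
F4 | step 6 | (3S,3aS,4R,7aR)-3-[(benzyloxy)methyl]-4-hydroxy-4-(iodomethyl)-7a-methylhexahydro-2-benzofuran-1(3H)-one | c1ccccc1COC[C@H]3OC(=O)[C@]4(C)CCC[C@@](CI)(O)[C@H]34
F5 | step 11 | 2-(LacCH2)cyclopentan-1-one N,N-dimethylhydrazone (C8 epimers) | CN(C)N=C1CCCC1C[C@H]3OC(=O)[C@]4(C)CCC[C@@](C)(O[Si](CC)(CC)CC)[C@H]34
F6 | step 11 | 2-(LacCH2)cyclopentan-1-one (C8 epimers) | O=C1CCCC1C[C@H]3OC(=O)[C@]4(C)CCC[C@@](C)(O[Si](CC)(CC)CC)[C@H]34
F7 | step 11 | trimethyl{[2-(LacCH2)cyclopent-1-en-1-yl]oxy}silane | C[Si](C)(C)OC1=C(C[C@H]3OC(=O)[C@]4(C)CCC[C@@](C)(O[Si](CC)(CC)CC)[C@H]34)CCC1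
F8 | step 14 | (2S,4S)-4-ethenyl-2-(LacCH2)-2-(prop-2-en-1-yl)cyclopentan-1-one (allyl and vinyl trans) | C=CC[C@@]1(C[C@H]3OC(=O)[C@]4(C)CCC[C@@](C)(O[Si](CC)(CC)CC)[C@H]34)C[C@H](C=C)CC1=O
F9 | step 16 | (1S,5S)-5-(LacCH2)-7-methylidenebicyclo[3.2.1]oct-2-en-6-one | C=C1[C@@H]2C=CC[C@@](C[C@H]3OC(=O)[C@]4(C)CCC[C@@](C)(O[Si](CC)(CC)CC)[C@H]34)(C2)C1=O
F10 | step 16 | (1S,5S,6S)-5-(LacCH2)-7-methylidenebicyclo[3.2.1]oct-2-en-6-ol (hydroxyl syn to the C9–C12 bridge) | C=C1[C@@H]2C=CC[C@@](C[C@H]3OC(=O)[C@]4(C)CCC[C@@](C)(O[Si](CC)(CC)CC)[C@H]34)(C2)[C@@H]1O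
F11 | step 16 | (1S,5S,6S)-5-(LacCH2)-7-methylidenebicyclo[3.2.1]oct-2-en-6-yl acetate | C=C1[C@@H]2C=CC[C@@](C[C@H]3OC(=O)[C@]4(C)CCC[C@@](C)(O[Si](CC)(CC)CC)[C@H]34)(C2)[C@@H]1OC(C)=O
F12 | step 16 | (1S,5R,6R)-5-(LacCH2)-7-methylidene-4-oxobicyclo[3.2.1]oct-2-en-6-yl acetate (C10 triethylsilyl ether of 32) | C=C1[C@@H]2C=CC(=O)[C@@](C[C@H]3OC(=O)[C@]4(C)CCC[C@@](C)(O[Si](CC)(CC)CC)[C@H]34)(C2)[C@@H]1OC(C)=O
A1 | alternative 1 | (1R,2S)-2-({[tert-butyl(dimethyl)silyl]oxy}methyl)-1,3-dimethylcyclohex-3-ene-1-carboxylic acid | OC(=O)[C@]1(C)CCC=C(C)[C@@H]1CO[Si](C)(C)C(C)(C)C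
A2 | alternative 2 | (3S,3aS,7aR)-3-[(benzyloxy)methyl]-4,7a-dimethyl-3a,6,7,7a-tetrahydro-2-benzofuran-1(3H)-one | c1ccccc1COC[C@H]2OC(=O)[C@]3(C)CCC=C(C)[C@H]23
A3 | alternative 3 | (1R,5R,6R)-5-(LacCH2)-7-methylidene-4-oxobicyclo[3.2.1]octan-6-yl acetate (11,12-dihydro target as C10 triethylsilyl ether) | C=C1[C@@H]2CCC(=O)[C@@](C[C@H]3OC(=O)[C@]4(C)CCC[C@@](C)(O[Si](CC)(CC)CC)[C@H]34)(C2)[C@@H]1OC(C)=O
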